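**Plan**

- Retrosynthesis cuts, in order: the C5–vinyl bond of the acrylic acid (Heck reaction on a C5 bromide); the C2–C3 bond of the dihydrofuran ring B (carbene C–H insertion); the O1–CH2 benzyl ether bond (Williamson), leaving a ring A arylacetate and a ring C benzyl bromide.
- Forward: the ring C bromide (from syringaldehyde) and the ring A bromophenol ester (from 2-(2-hydroxy-3-methoxyphenyl)acetic acid) are joined through O1; diazo transfer; ring B is closed by a Rh-catalysed 1,5 C–H insertion; the ester is epimerised and reduced; the acrylic acid is attached; the silyl ether is removed.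
- Enabling feature: C2 is both alpha to O1 and benzylic to the electron-rich ring C, so in the open precursor it is a CH2 with hydridic hydrogens, five atoms away from C3, the arylacetate carbon on ring A that can be made a donor/acceptor carbene.
- Stereochemistry: C2 from Rh2(R-PTTL)4, which selects one of the two enantiotopic C2 hydrogens; C3 from thermodynamic cis-to-trans epimerisation of the adjacent ester; the E alkene from the Heck reaction.

Key step: step 8

Assumption: the sense of induction of the N-phthaloyl-tert-leucinate dirhodium catalysts on 9 is taken to follow that of simpler 2-benzyloxyaryl diazoacetates, where the (S)-catalyst leads to (2R); hence the (R)-catalyst, made from Rh2(OAc)4 and N-phthaloyl-(R)-tert-leucine, is used. TIPS = tri(propan-2-yl)silyl.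

**Route**

Step 1
Reactants: 1 syringaldehyde (4-hydroxy-3,5-dimethoxybenzaldehyde)
Product: 2 3,5-dimethoxy-4-(TIPS-oxy)benzaldehyde
Conditions: TIPSCl (1.2 equiv), imidazole (2.5 equiv), DMF, rt to 40 °C
Reagents that add atoms: chlorotri(propan-2-yl)silane, CC(C)[Si](Cl)(C(C)C)C(C)C
Why: Imidazole-promoted silylation of an acidic para-formyl phenol; the bulky silyl ether later stops the ring C oxygen from expelling O1 as a quinone methide while C3 is still base-labile, and it comes off with fluoride at the end.

Step 2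
Reactants: 2 3,5-dimethoxy-4-(TIPS-oxy)benzaldehyde
Product: 3 [3,5-dimethoxy-4-(TIPS-oxy)phenyl]methanol
Conditions: NaBH4 (1.0 equiv), MeOH/THF, 0 °C
Reagents that add atoms: none
Why: Borohydride reduction of an aryl aldehyde, fast enough at 0 °C that the hindered aryl silyl ether should not be touched.

Step 3
Reactants: 3 [3,5-dimethoxy-4-(TIPS-oxy)phenyl]methanol
Product: 4 [4-(bromomethyl)-2,6-dimethoxyphenoxy]tri(propan-2-yl)silane
Conditions: PBr3 (0.4 equiv), Et2O, 0 °C; used without chromatography
Reagents that add atoms: phosphorus tribromide, BrP(Br)Br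
Why: Standard conversion of an electron-rich benzylic alcohol into its bromide; the product is reactive and is therefore carried on directly.

Step 4
Reactants: 5 2-(2-hydroxy-3-methoxyphenyl)acetic acid
Product: 6 methyl 2-(2-hydroxy-3-methoxyphenyl)acetate
Conditions: MeOH, H2SO4 (cat.), reflux
Reagents that add atoms: methanol, CO
Why: Fischer esterification, where the large excess of methanol should favour the open methyl ester over the benzofuranone lactone.

Step 5
Reactants: 6 methyl 2-(2-hydroxy-3-methoxyphenyl)acetate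
Product: 7 methyl 2-(5-bromo-2-hydroxy-3-methoxyphenyl)acetate
Conditions: NBS (1.02 equiv), MeCN, 0 °C to rt
Reagents that add atoms: N-bromosuccinimide, O=C1CCC(=O)N1Br
Why: Electrophilic aromatic bromination directed by the free hydroxyl, whose two ortho positions are blocked, so the bromine should enter para to it (the later C5).

Step 6
Reactants: 7 methyl 2-(5-bromo-2-hydroxy-3-methoxyphenyl)acetate; 4 [4-(bromomethyl)-2,6-dimethoxyphenoxy]tri(propan-2-yl)silane
Product: 8 methyl 2-[5-bromo-2-{[3,5-dimethoxy-4-(TIPS-oxy)phenyl]methoxy}-3-methoxyphenyl]acetate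
Conditions: K2CO3 (2 equiv), DMF, rt
Reagents that add atoms: none
Why: Williamson ether synthesis of a phenoxide with a very reactive benzylic bromide; K2CO3 is too weak to deprotonate the arylacetate carbon, so only O-alkylation is expected.

Step 7
Reactants: 8 methyl 2-[5-bromo-2-{[3,5-dimethoxy-4-(TIPS-oxy)phenyl]methoxy}-3-methoxyphenyl]acetate
Product: 9 methyl 2-[5-bromo-2-{[3,5-dimethoxy-4-(TIPS-oxy)phenyl]methoxy}-3-methoxyphenyl]-2-diazoacetate
Conditions: 4-acetamidobenzenesulfonyl azide (1.3 equiv), DBU (1.5 equiv), MeCN, 0 °C to rt, dark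
Reagents that add atoms: 4-acetamidobenzenesulfonyl azide, CC(=O)Nc1ccc(cc1)S(=O)(=O)N=[N+]=[N-]
Why: Regitz diazo transfer to the benzylic, ester-activated CH2 of an arylacetate, the standard entry to aryldiazoacetates.

Step 8
Reactants: 9 methyl 2-[5-bromo-2-{[3,5-dimethoxy-4-(TIPS-oxy)phenyl]methoxy}-3-methoxyphenyl]-2-diazoacetate
Product: 10 methyl (2S,3R)-5-bromo-2-[3,5-dimethoxy-4-(TIPS-oxy)phenyl]-7-methoxy-2,3-dihydro-1-benzofuran-3-carboxylate (cis)
Conditions: Rh2(R-PTTL)4 [dirhodium tetrakis(N-phthaloyl-(R)-tert-leucinate)] (1–2 mol %), toluene, −78 °C, slow addition of 9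
Reagents that add atoms: none
Why: The catalyst expels N2 from 9 to give an electrophilic donor/acceptor rhodium carbenoid at C3, which inserts into a C2–H bond through a concerted, asynchronous three-centre transition state with hydride-like transfer, the positive charge building at C2 being stabilised by O1 and by ring C. The closest known reaction type is the enantioselective intramolecular 1,5 C–H insertion of methyl 2-(2-benzyloxyaryl)-2-diazoacetates with chiral dirhodium carboxylates, which gives cis-2-aryl-2,3-dihydrobenzofuran-3-carboxylates. Ring B closes in the 1,5-insertion mode (C3, C3a, C7a, O1, C2), the five-membered transition state being the only strain-free one available, since attack of O1 on the carbene would need a four-membered oxonium ylide and no other C–H bond is within reach. C2 is controlled by the chiral carboxylate pocket, which tells the two enantiotopic benzylic hydrogens apart and inserts with retention; C3 is controlled relative to C2 by the transition-state geometry, which should place aryl and ester cis, and is corrected in step 9. The step needs chemoselectivity for C–H insertion over Büchner-type attack on ring C, carbene dimerisation and O–H insertion; the doubly activated C2–H, the low temperature, the dry non-coordinating solvent and the slow addition should secure it, while the aryl bromide, silyl ether and methoxy groups are inert to the carbenoid.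

Step 9
Reactants: 10 methyl (2S,3R)-cis ester
Product: 11 methyl (2S,3S)-5-bromo-2-[3,5-dimethoxy-4-(TIPS-oxy)phenyl]-7-methoxy-2,3-dihydro-1-benzofuran-3-carboxylate (trans)
Conditions: NaOMe (0.2 equiv), MeOH/THF (1:1), 0 °C to rt; AcOH quench
Reagents that add atoms: none
Why: Thermodynamic epimerisation at C3 through the ester enolate to the less crowded trans isomer; C2 should stay intact because beta-elimination of O1 is the reverse of a 5-endo-trig closure (the C2–O1 bond lies in the enolate plane) and the silyl ether blocks a quinone methide pathway.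

Step 10
Reactants: 11 methyl (2S,3S)-trans ester
Product: 12 [(2S,3R)-5-bromo-2-[3,5-dimethoxy-4-(TIPS-oxy)phenyl]-7-methoxy-2,3-dihydro-1-benzofuran-3-yl]methanol
Conditions: i-Bu2AlH (3 equiv), CH2Cl2, −78 to 0 °C; aqueous potassium sodium tartrate work-up
Reagents that add atoms: none
Why: Non-basic hydride reduction of the ester to the primary alcohol, which fixes C3 for good (the descriptor changes only because the priorities change) and leaves the aryl bromide and silyl ether alone.

Step 11
Reactants: 12 the (2S,3R)-bromo alcohol; 13 acrylic acid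
Product: 14 (E)-3-[(2S,3R)-2-[3,5-dimethoxy-4-(TIPS-oxy)phenyl]-3-(hydroxymethyl)-7-methoxy-2,3-dihydro-1-benzofuran-5-yl]prop-2-enoic acid
Conditions: Pd(OAc)2 (5 mol %), P(o-tol)3 (12 mol %), Et3N (4 equiv), DMF, 100 °C
Reagents that add atoms: none
Why: Mizoroki–Heck arylation of acrylic acid at its terminal carbon by the unhindered C5 bromide; syn insertion and syn beta-hydride elimination should give the E-cinnamic acid directly, with no ester to differentiate from the C3 substituent.

Step 12
Reactants: 14 the silyl-protected E-acid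
Product: 15 (E)-3-[(2S,3R)-2-(4-hydroxy-3,5-dimethoxyphenyl)-3-(hydroxymethyl)-7-methoxy-2,3-dihydro-1-benzofuran-5-yl]prop-2-enoic acid (target)
Conditions: n-Bu4NF (2.5 equiv), THF, 0 °C; then 1 M HCl work-up
Reagents that add atoms: none
Why: Fluoride cleavage of the aryl silyl ether under cold, brief conditions; C3 is no longer epimerisable, so transient phenoxide formation cannot erode the configuration.

**Compound list**

1 | syringaldehyde (4-hydroxy-3,5-dimethoxybenzaldehyde) | COc1cc(C=O)cc(OC)c1O | starting material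
2 | 3,5-dimethoxy-4-(TIPS-oxy)benzaldehyde | COc1cc(C=O)cc(OC)c1O[Si](C(C)C)(C(C)C)C(C)C | intermediate
3 | [3,5-dimethoxy-4-(TIPS-oxy)phenyl]methanol | COc1cc(CO)cc(OC)c1O[Si](C(C)C)(C(C)C)C(C)C | intermediate
4 | [4-(bromomethyl)-2,6-dimethoxyphenoxy]tri(propan-2-yl)silane | COc1cc(CBr)cc(OC)c1O[Si](C(C)C)(C(C)C)C(C)C | intermediate
5 | 2-(2-hydroxy-3-methoxyphenyl)acetic acid | COc1cccc(CC(=O)O)c1O | starting material
6 | methyl 2-(2-hydroxy-3-methoxyphenyl)acetate | COC(=O)Cc1cccc(OC)c1O | intermediate
7 | methyl 2-(5-bromo-2-hydroxy-3-methoxyphenyl)acetate | COC(=O)Cc1cc(Br)cc(OC)c1O | intermediate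
8 | methyl 2-[5-bromo-2-{[3,5-dimethoxy-4-(TIPS-oxy)phenyl]methoxy}-3-methoxyphenyl]acetate | COC(=O)Cc1cc(Br)cc(OC)c1OCc1cc(OC)c(O[Si](C(C)C)(C(C)C)C(C)C)c(OC)c1 | intermediate
9 | methyl 2-[5-bromo-2-{[3,5-dimethoxy-4-(TIPS-oxy)phenyl]methoxy}-3-methoxyphenyl]-2-diazoacetate | COC(=O)C(=[N+]=[N-])c1cc(Br)cc(OC)c1OCc1cc(OC)c(O[Si](C(C)C)(C(C)C)C(C)C)c(OC)c1 | intermediate
10 | methyl (2S,3R)-5-bromo-2-[3,5-dimethoxy-4-(TIPS-oxy)phenyl]-7-methoxy-2,3-dihydro-1-benzofuran-3-carboxylate (cis) | COc1cc([C@H]2Oc3c(OC)cc(Br)cc3[C@H]2C(=O)OC)cc(OC)c1O[Si](C(C)C)(C(C)C)C(C)C | intermediate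
11 | methyl (2S,3S)-5-bromo-2-[3,5-dimethoxy-4-(TIPS-oxy)phenyl]-7-methoxy-2,3-dihydro-1-benzofuran-3-carboxylate (trans) | COc1cc([C@H]2Oc3c(OC)cc(Br)cc3[C@@H]2C(=O)OC)cc(OC)c1O[Si](C(C)C)(C(C)C)C(C)C | intermediate
12 | [(2S,3R)-5-bromo-2-[3,5-dimethoxy-4-(TIPS-oxy)phenyl]-7-methoxy-2,3-dihydro-1-benzofuran-3-yl]methanol | COc1cc([C@H]2Oc3c(OC)cc(Br)cc3[C@@H]2CO)cc(OC)c1O[Si](C(C)C)(C(C)C)C(C)C | intermediate
13 | acrylic acid | C=CC(=O)O | starting material
14 | (E)-3-[(2S,3R)-2-[3,5-dimethoxy-4-(TIPS-oxy)phenyl]-3-(hydroxymethyl)-7-methoxy-2,3-dihydro-1-benzofuran-5-yl]prop-2-enoic acid | COc1cc([C@H]2Oc3c(OC)cc(/C=C/C(=O)O)cc3[C@@H]2CO)cc(OC)c1O[Si](C(C)C)(C(C)C)C(C)C | intermediate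
15 | (E)-3-[(2S,3R)-2-(4-hydroxy-3,5-dimethoxyphenyl)-3-(hydroxymethyl)-7-methoxy-2,3-dihydro-1-benzofuran-5-yl]prop-2-enoic acid | COc1cc([C@H]2Oc3c(OC)cc(/C=C/C(=O)O)cc3[C@@H]2CO)cc(OC)c1O | target

**Step count and risks**

Total: 12 steps. Longest linear sequence: 10 steps (steps 1–3 and 6–12, from syringaldehyde); the ring A branch (steps 4 and 5) joins at step 6.

Steps most likely to fail:

1. Step 8. The two enantiotopic C2 hydrogens may not be told apart well enough next to the 7-methoxy group, or the carbenoid may be diverted into attack on the very electron-rich ring C. The fallback takes the C2–C3 bond and the C3 configuration from an auxiliary-controlled syn-aldol reaction and closes ring B at O1–C2 instead. It sets out from 7 (with aldehyde 2) and comes back at 12. Phenol 7 is capped as the methoxymethyl ether, methyl 2-[5-bromo-3-methoxy-2-(methoxymethoxy)phenyl]acetate F1 (MOMCl, i-Pr2NEt, CH2Cl2). F1 is saponified to the acid F2 (LiOH, THF/H2O, 0 °C). F2 acylates (S)-4-benzyl-1,3-oxazolidin-2-one (t-BuCOCl, Et3N, LiCl, THF) to give the imide F3. The Z-boron enolate of F3 (n-Bu2BOTf, i-Pr2NEt, CH2Cl2, −78 °C) adds to aldehyde 2 in an Evans syn-aldol reaction to give the adduct F4, whose alpha carbon already has the arrangement of C3. LiBH4 (THF/MeOH, 0 °C) releases the auxiliary and gives the diol F5. HCl in MeOH at rt removes the MOM group to give the phenol diol F6 (not isolated) and ionises the benzylic alcohol to the cation stabilised by ring C; the phenol captures it to give the thermodynamically preferred trans ring of 12.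

2. Step 9. Epimerisation at C3 may stall short of completion, methoxide may strip the silyl ether, or the enolate may open ring B and scramble C2. The fallback corrects C2 instead of C3 and uses no base. It sets out from 9 and comes back at 12. Insertion with the enantiomeric catalyst Rh2(S-PTTL)4 (toluene, −78 °C) should give the methyl (2R,3S)-cis ester F7, in which C3 already has the spatial arrangement of the target. i-Bu2AlH (CH2Cl2, −78 to 0 °C) reduces it to the (2R,3R)-cis alcohol F8. Catalytic CF3SO3H in CH2Cl2 then ionises the C2–O1 bond reversibly to the ring C-stabilised benzylic cation, which should re-close to the more stable trans isomer 12, with C3 untouched.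

3. Step 11. Oxidative addition into the electron-rich C5–Br bond may be slow, so that protodebromination or loss of the silyl group competes at the temperature needed. The fallback builds the acid by condensation instead of cross-coupling. It sets out from 12 and comes back at 14. Bromine–lithium exchange (n-BuLi, 2.2 equiv, THF, −78 °C, the first equivalent forming the lithium alkoxide) followed by DMF gives the 5-carbaldehyde F9. Knoevenagel–Doebner condensation with malonic acid (pyridine, piperidine cat., 80 °C) goes through the arylidenemalonic acid F10 (not isolated), which decarboxylates to the E-acid 14.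

**Further compounds**

F1 | step 8 | methyl 2-[5-bromo-3-methoxy-2-(methoxymethoxy)phenyl]acetate | COCOc1c(CC(=O)OC)cc(Br)cc1OC
F2 | step 8 | 2-[5-bromo-3-methoxy-2-(methoxymethoxy)phenyl]acetic acid | COCOc1c(CC(=O)O)cc(Br)cc1OC
F3 | step 8 | (4S)-4-benzyl-3-{2-[5-bromo-3-methoxy-2-(methoxymethoxy)phenyl]acetyl}-1,3-oxazolidin-2-one | COCOc1c(CC(=O)N2[C@@H](Cc3ccccc3)COC2=O)cc(Br)cc1OC
F4 | step 8 | (4S)-4-benzyl-3-[(2S,3S)-2-[5-bromo-3-methoxy-2-(methoxymethoxy)phenyl]-3-[3,5-dimethoxy-4-(TIPS-oxy)phenyl]-3-hydroxypropanoyl]-1,3-oxazolidin-2-one | COCOc1c([C@@H]([C@H](O)c2cc(OC)c(O[Si](C(C)C)(C(C)C)C(C)C)c(OC)c2)C(=O)N2[C@@H](Cc3ccccc3)COC2=O)cc(Br)cc1OC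
F5 | step 8 | (1S,2R)-2-[5-bromo-3-methoxy-2-(methoxymethoxy)phenyl]-1-[3,5-dimethoxy-4-(TIPS-oxy)phenyl]propane-1,3-diol | COCOc1c([C@@H]([C@H](O)c2cc(OC)c(O[Si](C(C)C)(C(C)C)C(C)C)c(OC)c2)CO)cc(Br)cc1OC
F6 | step 8 | (1S,2R)-2-(5-bromo-2-hydroxy-3-methoxyphenyl)-1-[3,5-dimethoxy-4-(TIPS-oxy)phenyl]propane-1,3-diol | Oc1c([C@@H]([C@H](O)c2cc(OC)c(O[Si](C(C)C)(C(C)C)C(C)C)c(OC)c2)CO)cc(Br)cc1OC
F7 | step 9 | methyl (2R,3S)-5-bromo-2-[3,5-dimethoxy-4-(TIPS-oxy)phenyl]-7-methoxy-2,3-dihydro-1-benzofuran-3-carboxylate (cis) | COc1cc([C@@H]2Oc3c(OC)cc(Br)cc3[C@@H]2C(=O)OC)cc(OC)c1O[Si](C(C)C)(C(C)C)C(C)C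
F8 | step 9 | [(2R,3R)-5-bromo-2-[3,5-dimethoxy-4-(TIPS-oxy)phenyl]-7-methoxy-2,3-dihydro-1-benzofuran-3-yl]methanol (cis) | COc1cc([C@@H]2Oc3c(OC)cc(Br)cc3[C@@H]2CO)cc(OC)c1O[Si](C(C)C)(C(C)C)C(C)C
F9 | step 11 | (2S,3R)-2-[3,5-dimethoxy-4-(TIPS-oxy)phenyl]-3-(hydroxymethyl)-7-methoxy-2,3-dihydro-1-benzofuran-5-carbaldehyde | COc1cc([C@H]2Oc3c(OC)cc(C=O)cc3[C@@H]2CO)cc(OC)c1O[Si](C(C)C)(C(C)C)C(C)C
F10 | step 11 | 2-{[(2S,3R)-2-[3,5-dimethoxy-4-(TIPS-oxy)phenyl]-3-(hydroxymethyl)-7-methoxy-2,3-dihydro-1-benzofuran-5-yl]methylidene}propanedioic acid | COc1cc([C@H]2Oc3c(OC)cc(C=C(C(=O)O)C(=O)O)cc3[C@@H]2CO)cc(OC)c1O[Si](C(C)C)(C(C)C)C(C)C
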